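**Plan**
- Retrosynthesis: the C8–OMe bond is cut first (methoxylation of an 8-iodide, itself from C8–H), then O1–C2 of ring C (6-endo oxa-Michael closure of an o-hydroxyaryl ynone).
- The ynone is then cut at C8a–O1 and C4a–C4 together. O1 and the C4 carbonyl carbon sit on the neighbouring ring-A carbons C8a and C4a, which is the pattern a carboxylic acid delivers across an aryne; the 5-OMe next to C4a steers the addition.
- Forward: ring A enters as a 3,5-dimethoxyaryne precursor (from 3,5-dimethoxyphenol), ring B as 3-(2,3,4-trimethoxyphenyl)propiolic acid (from the aldehyde). They are joined by aryne C–O insertion without ring closure, ring C is closed next, and C8 is oxygenated last.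
- Stereochemistry: the target is achiral; only regiochemistry (ortho-lithiation, aryne addition, C8 iodination) has to be controlled.

Key step: step 6

Remark: the target has no stereocentre, and reagents that carry no compound number are taken as purchased.

**Step 1**
Reactants: 1 3,5-dimethoxyphenol
Product: 2 3,5-dimethoxyphenyl isopropylcarbamate
Conditions: i-PrNCO, Et3N (cat.), CH2Cl2, rt
Reagents that add atoms: isopropyl isocyanate, CC(C)N=C=O
Why: Base-catalysed addition of a phenol to an isocyanate (carbamoylation) should install cleanly the secondary carbamate that serves as a strong yet easily removed ortho-directing group.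

**Step 2**
Reactants: 2 3,5-dimethoxyphenyl isopropylcarbamate
Product: 6 3,5-dimethoxy-2-(trimethylsilyl)phenyl isopropylcarbamate, via N-silyl carbamate 3 (not isolated), via aryllithium 4 (not isolated), via bis-silyl carbamate 5 (not isolated)
Conditions: TMSOTf, TMEDA, Et2O, rt; n-BuLi (2.1 equiv), TMEDA, −78 °C; TMSCl, −78 °C to rt; aq. NH4Cl/MeOH work-up
Reagents that add atoms: chlorotrimethylsilane, C[Si](C)(C)Cl
Why: Directed ortho-metalation of the carbamate, N-silylated in the flask, should take place at C2 (equivalent to C6 by symmetry), the site activated jointly by the carbamate and a methoxy group, and the aryllithium is silylated at low temperature before an anionic Fries shift can start, the labile N–Si bond being hydrolysed on the mild work-up.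

**Step 3**
Reactants: 6 3,5-dimethoxy-2-(trimethylsilyl)phenyl isopropylcarbamate
Product: 8 3,5-dimethoxy-2-(trimethylsilyl)phenyl trifluoromethanesulfonate, via silylphenol 7 (not isolated)
Conditions: DBU, Et2NH, MeCN, 40 °C; then PhNTf2, rt
Reagents that add atoms: N-phenylbis(trifluoromethanesulfonimide), O=S(=O)(N(c1ccccc1)S(=O)(=O)C(F)(F)F)C(F)(F)F
Why: E1cB cleavage of the secondary carbamate (loss of isopropyl isocyanate, trapped by Et2NH as a urea) frees the phenoxide under non-acidic conditions that spare the electron-rich aryl–Si bond, and O-sulfonylation in the same pot should give the Kobayashi-type aryne precursor.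

**Step 4**
Reactants: 9 2,3,4-trimethoxybenzaldehyde
Product: 10 1-(2,2-dibromovinyl)-2,3,4-trimethoxybenzene
Conditions: CBr4, PPh3, CH2Cl2, 0 °C
Reagents that add atoms: carbon tetrabromide, BrC(Br)(Br)Br
Why: Corey–Fuchs dibromo-olefination, a Wittig reaction of the ylide Ph3P=CBr2 made in the flask, is routine for electron-rich aryl aldehydes.

**Step 5**
Reactants: 10 1-(2,2-dibromovinyl)-2,3,4-trimethoxybenzene
Product: 12 3-(2,3,4-trimethoxyphenyl)propiolic acid, via lithium acetylide 11 (not isolated)
Conditions: n-BuLi (2.1 equiv), THF, −78 °C; CO2, −78 °C to rt; aq. HCl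
Reagents that add atoms: carbon dioxide, O=C=O
Why: In the second stage of the Corey–Fuchs sequence, Br–Li exchange and a Fritsch–Buttenberg–Wiechell-type 1,2-shift should deliver the lithium acetylide, whose carboxylation with CO2 gives the arylpropiolic acid.

**Step 6**
Reactants: 8 3,5-dimethoxy-2-(trimethylsilyl)phenyl trifluoromethanesulfonate; 12 3-(2,3,4-trimethoxyphenyl)propiolic acid
Product: 14 1-(2-hydroxy-4,6-dimethoxyphenyl)-3-(2,3,4-trimethoxyphenyl)prop-2-yn-1-one, via 3,5-dimethoxybenzyne 13 (not isolated)
Conditions: CsF (4 equiv), THF, sealed tube, 100 °C; AcOH quench once 12 is consumed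
Reagents that add atoms: none
Why: Fluoride removes the silyl group of 8 and triflate departs to give aryne 13; the cesium carboxylate of 12 adds through oxygen to the aryne carbon remote from the flanking methoxy group, and the aryl anion held ortho to the acyloxy group attacks the ester carbonyl to give a four-membered benzoxete-type alkoxide that opens to the o-acylphenoxide, so that C8a–O1 and C4a–C4 form in one operation. The closest known reaction type is the fluoride-induced formal insertion of arynes into the C–O bond of carboxylic acids to give o-hydroxyaryl ketones, which follows the logic of an anionic Fries-type 1,3-O-to-C acyl shift. No ring of the target is closed and no stereocentre is created; the product keeps C2 and C3 as an alkyne, the oxidation level needed for the later pyranone closure. The selectivity required is regiochemical: the inductively withdrawing methoxy group next to the aryne bond makes the distal carbon the electrophilic one and stabilises the negative charge developing at the proximal carbon, so the acyl group ends between the hydroxyl and a methoxy group as the 2-hydroxy-4,6-dimethoxy pattern requires. Attack of the phenoxide on the ynone in the flask should be held back by the moderate temperature, the chelated and weakly nucleophilic state of the o-acylphenol and the acid quench, and any material that does close in the aprotic fluoride medium is expected to do so 6-endo to flavone 15, the next compound of the route.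

**Step 7**
Reactants: 14 1-(2-hydroxy-4,6-dimethoxyphenyl)-3-(2,3,4-trimethoxyphenyl)prop-2-yn-1-one
Product: 15 5,7-dimethoxy-2-(2,3,4-trimethoxyphenyl)-4H-chromen-4-one
Conditions: DMAP (20 mol %), DMF, 40 °C
Reagents that add atoms: none
Why: In this nucleophilic-amine-catalysed oxa-Michael cyclisation DMAP adds to the β-carbon of the ynone and the phenol closes 6-endo on the activated enone with loss of DMAP, which in an aprotic medium should avoid the 5-exo aurone pathway.

**Step 8**
Reactants: 15 5,7-dimethoxy-2-(2,3,4-trimethoxyphenyl)-4H-chromen-4-one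
Product: 16 8-iodo-5,7-dimethoxy-2-(2,3,4-trimethoxyphenyl)-4H-chromen-4-one
Conditions: NIS (1.05 equiv), DMF, rt to 50 °C, dark
Reagents that add atoms: N-iodosuccinimide, O=C1CCC(=O)N1I
Why: In this electrophilic aromatic iodination C8 of a fully O-methylated 5,7-dioxygenated flavone (para to 5-OMe, ortho to 7-OMe and to the ring oxygen) should be the most nucleophilic and least hindered position, since C6 is buttressed by two methoxy groups and ring B is less activated than the phloroglucinol-type ring A.

**Step 9**
Reactants: 16 8-iodo-5,7-dimethoxy-2-(2,3,4-trimethoxyphenyl)-4H-chromen-4-one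
Product: 17 2',3',4',5,7,8-hexamethoxyflavone (5,7,8-trimethoxy-2-(2,3,4-trimethoxyphenyl)-4H-chromen-4-one)
Conditions: NaOMe, CuBr, MeOH–DMF, 110 °C
Reagents that add atoms: sodium methoxide, [Na+].[O-]C
Why: Copper-mediated Ullmann-type methoxylation of an aryl iodide is the standard way to turn 8-halo polymethoxyflavones into their 8-methoxy congeners, and the flanking oxygen substituents should not block it.

**Compound list**
1 | 3,5-dimethoxyphenol | COc1cc(O)cc(OC)c1 | starting material
2 | 3,5-dimethoxyphenyl isopropylcarbamate | COc1cc(OC)cc(OC(=O)NC(C)C)c1 | intermediate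
3 | 3,5-dimethoxyphenyl isopropyl(trimethylsilyl)carbamate (N-silyl carbamate, formed in the flask) | COc1cc(OC)cc(OC(=O)N(C(C)C)[Si](C)(C)C)c1 | intermediate
4 | [2-((isopropyl(trimethylsilyl)carbamoyl)oxy)-4,6-dimethoxyphenyl]lithium (aryllithium, formed in the flask) | COc1cc(OC)c([Li])c(OC(=O)N(C(C)C)[Si](C)(C)C)c1 | intermediate
5 | 3,5-dimethoxy-2-(trimethylsilyl)phenyl isopropyl(trimethylsilyl)carbamate (bis-silyl carbamate, formed in the flask) | COc1cc(OC)c([Si](C)(C)C)c(OC(=O)N(C(C)C)[Si](C)(C)C)c1 | intermediate
6 | 3,5-dimethoxy-2-(trimethylsilyl)phenyl isopropylcarbamate | COc1cc(OC)c([Si](C)(C)C)c(OC(=O)NC(C)C)c1 | intermediate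
7 | 3,5-dimethoxy-2-(trimethylsilyl)phenol (silylphenol, formed in the flask) | COc1cc(O)c([Si](C)(C)C)c(OC)c1 | intermediate
8 | 3,5-dimethoxy-2-(trimethylsilyl)phenyl trifluoromethanesulfonate | COc1cc(OC)c([Si](C)(C)C)c(OS(=O)(=O)C(F)(F)F)c1 | intermediate
9 | 2,3,4-trimethoxybenzaldehyde | COc1ccc(C=O)c(OC)c1OC | starting material
10 | 1-(2,2-dibromovinyl)-2,3,4-trimethoxybenzene | COc1ccc(C=C(Br)Br)c(OC)c1OC | intermediate
11 | lithium (2,3,4-trimethoxyphenyl)acetylide (formed in the flask) | [Li]C#Cc1ccc(OC)c(OC)c1OC | intermediate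
12 | 3-(2,3,4-trimethoxyphenyl)propiolic acid | COc1ccc(C#CC(=O)O)c(OC)c1OC | intermediate
13 | 3,5-dimethoxybenzyne (1,2-didehydro-3,5-dimethoxybenzene, formed in the flask) | COC1=CC(OC)=CC#C1 | intermediate
14 | 1-(2-hydroxy-4,6-dimethoxyphenyl)-3-(2,3,4-trimethoxyphenyl)prop-2-yn-1-one | COc1cc(O)c(C(=O)C#Cc2ccc(OC)c(OC)c2OC)c(OC)c1 | intermediate
15 | 5,7-dimethoxy-2-(2,3,4-trimethoxyphenyl)-4H-chromen-4-one | COc1ccc(-c2cc(=O)c3c(OC)cc(OC)cc3o2)c(OC)c1OC | intermediate
16 | 8-iodo-5,7-dimethoxy-2-(2,3,4-trimethoxyphenyl)-4H-chromen-4-one | COc1ccc(-c2cc(=O)c3c(OC)cc(OC)c(I)c3o2)c(OC)c1OC | intermediate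
17 | 2',3',4',5,7,8-hexamethoxyflavone | COc1ccc(-c2cc(=O)c3c(OC)cc(OC)c(OC)c3o2)c(OC)c1OC | target

**Count**
Total steps: 9. Longest linear sequence: 7 steps (1 → 2 → 6 → 8 → 14 → 15 → 16 → 17); the acid branch (9 → 10 → 12) adds 2 steps.

**Steps most likely to fail**

Step 6. Several processes could erode the insertion:
- protonation of the aryl anion before acyl transfer, which leaves the aryl ester;
- thermal loss of CO2 from the propiolate;
- addition to the aryne with the wrong orientation;
- closure of the phenoxide on the ynone in the flask, partly in the 5-exo sense.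

Fallback: setting out from aldehyde 9, Claisen–Schmidt condensation with purchased 2'-hydroxy-4',6'-dimethoxyacetophenone (KOH, EtOH, rt) would give the chalcone (E)-1-(2-hydroxy-4,6-dimethoxyphenyl)-3-(2,3,4-trimethoxyphenyl)prop-2-en-1-one F1. Oxidative cyclisation of F1 (I2 cat., DMSO, 130 °C) comes back to the route at flavone 15.

Step 8. Iodination could occur at C6, at C3 of the pyranone or on the trimethoxyphenyl ring, or run on to a di-iodide.

Fallback: setting out from flavone 15, the 8-oxygen is brought in by phenoxide oxidation instead of halogenation.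
- Chelation-controlled cleavage of the 5-methyl ether (AlCl3, MeCN, 50 °C) would give 5-hydroxy-7-methoxy-2-(2,3,4-trimethoxyphenyl)-4H-chromen-4-one F2.
- Elbs persulfate oxidation (K2S2O8, aq. KOH–pyridine, rt) attacks para to the phenoxide, hence at C8, and would give potassium 5-hydroxy-7-methoxy-4-oxo-2-(2,3,4-trimethoxyphenyl)-4H-chromen-8-yl sulfate F3.
- Acid hydrolysis (aq. HCl, Na2SO3, 80 °C) would release 5,8-dihydroxy-7-methoxy-2-(2,3,4-trimethoxyphenyl)-4H-chromen-4-one F4.
- Exhaustive methylation (Me2SO4, K2CO3, acetone, reflux) comes back to the route at target 17.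

Step 9. Reductive loss of iodine, opening of the pyranone by methoxide or demethylation at O5 could compete with the C–O coupling.

Fallback: setting out from iodide 16, the C–O bond is made through boron.
- Miyaura borylation (B2pin2, PdCl2(dppf), KOAc, dioxane, 90 °C) would give 5,7-dimethoxy-8-(4,4,5,5-tetramethyl-1,3,2-dioxaborolan-2-yl)-2-(2,3,4-trimethoxyphenyl)-4H-chromen-4-one F5.
- Mild oxidation (NaBO3·4H2O, THF–H2O, rt) would give 8-hydroxy-5,7-dimethoxy-2-(2,3,4-trimethoxyphenyl)-4H-chromen-4-one F6.
- O-Methylation (MeI, K2CO3, acetone, reflux) comes back to the route at target 17.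

**Further compounds**
F1 | step 6 | (E)-1-(2-hydroxy-4,6-dimethoxyphenyl)-3-(2,3,4-trimethoxyphenyl)prop-2-en-1-one | COc1cc(O)c(C(=O)/C=C/c2ccc(OC)c(OC)c2OC)c(OC)c1
F2 | step 8 | 5-hydroxy-7-methoxy-2-(2,3,4-trimethoxyphenyl)-4H-chromen-4-one | COc1ccc(-c2cc(=O)c3c(O)cc(OC)cc3o2)c(OC)c1OC
F3 | step 8 | potassium 5-hydroxy-7-methoxy-4-oxo-2-(2,3,4-trimethoxyphenyl)-4H-chromen-8-yl sulfate | COc1ccc(-c2cc(=O)c3c(O)cc(OC)c(OS(=O)(=O)[O-])c3o2)c(OC)c1OC.[K+]
F4 | step 8 | 5,8-dihydroxy-7-methoxy-2-(2,3,4-trimethoxyphenyl)-4H-chromen-4-one | COc1ccc(-c2cc(=O)c3c(O)cc(OC)c(O)c3o2)c(OC)c1OC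
F5 | step 9 | 5,7-dimethoxy-8-(4,4,5,5-tetramethyl-1,3,2-dioxaborolan-2-yl)-2-(2,3,4-trimethoxyphenyl)-4H-chromen-4-one | COc1ccc(-c2cc(=O)c3c(OC)cc(OC)c(B4OC(C)(C)C(C)(C)O4)c3o2)c(OC)c1OC
F6 | step 9 | 8-hydroxy-5,7-dimethoxy-2-(2,3,4-trimethoxyphenyl)-4H-chromen-4-one | COc1ccc(-c2cc(=O)c3c(OC)cc(OC)c(O)c3o2)c(OC)c1OC
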